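**Plan**

1. Lignan numbering: C7 = ring carbon bearing the aryl group, C8 = ring carbon bearing C9H2OH, C8' = ring carbon bearing the C7'H2 aryl arm, C9' = ring OCH2.
2. Retrosynthetic cuts, in order: C9 alcohol to a C9 acid; C7'–H to a benzylic lactone C7'–O bond; C8–H to a C8 ester; the C7'–aryl bond (aryl Grignard on a C7' aldehyde, itself from a vinyl group); last, the oxolane at C7–O and C8–C8'.
3. Enabling feature: O–C9'–C8' with its one-carbon branch C7' is a ring-opened 2-vinyloxirane, and C7–C8 with a carboxyl-level C9 is an arylidene malonate, so the oxolane is a formal [3+2] adduct of the two.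
4. Forward: the oxolane (the only ring of the target) closes first in the palladium annulation. The vinyl group is then cut to the C7' aldehyde, the second aryl group is added, a temporary γ-lactone ring closes, loses its extra ester and is reopened by hydrogenolysis; the acid is reduced last.
5. Stereochemistry: C8' from the chiral ligand acting on the racemic epoxide; C7 trans to C8' from the ring closure; C8 from the cis-fused lactone (only the ester cis to C7' can lactonise, and decarboxylation can only give the cis bicycle).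

Key step: step 3

Assumption: the (R,R)-configured ligand is taken to deliver the (4R) vinyl-bearing carbon of 6; should the opposite sense be found, the (S,S)-ligand is used and nothing else changes.

**Route**

Step 1
Reactants: 1 syringaldehyde (4-hydroxy-3,5-dimethoxybenzaldehyde)
Product: 2 4-(benzyloxy)-3,5-dimethoxybenzaldehyde
Conditions: BnBr, K2CO3, DMF, 60 °C
Reagents that add atoms: benzyl bromide, BrCc1ccccc1
Why: Williamson ether synthesis, in which the phenoxide formed by K2CO3 displaces bromide from benzyl bromide while the aldehyde is untouched.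

Step 2
Reactants: 2 4-(benzyloxy)-3,5-dimethoxybenzaldehyde; 3 dimethyl malonate
Product: 4 dimethyl 2-[4-(benzyloxy)-3,5-dimethoxybenzylidene]malonate
Conditions: piperidine (cat.), AcOH (cat.), toluene, reflux, Dean–Stark trap
Reagents that add atoms: none
Why: Knoevenagel condensation driven by azeotropic removal of water, with no alkene geometry to control because the malonate is symmetrical.

Step 3
Reactants: 4 dimethyl 2-[4-(benzyloxy)-3,5-dimethoxybenzylidene]malonate; 5 racemic 2-vinyloxirane
Product: 6 dimethyl (2R,4R)-2-[4-(benzyloxy)-3,5-dimethoxyphenyl]-4-ethenyloxolane-3,3-dicarboxylate (2,4-trans)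
Conditions: Pd2(dba)3·CHCl3 (2.5 mol %), (R,R)-DACH-naphthyl ligand N,N'-[(1R,2R)-cyclohexane-1,2-diyl]bis[2-(diphenylphosphanyl)naphthalene-1-carboxamide] (7.5 mol %), 5 (2 equiv), THF, 0 °C → rt
Reagents that add atoms: none
Why: Zerovalent palladium ionises the vinyloxirane to an alkoxide-bearing π-allylpalladium zwitterion; its alkoxide adds reversibly to the benzylidene carbon of 4 (oxa-Michael, C7–O) and the malonate carbanion so formed attacks the internal allyl carbon anti to palladium (allylic alkylation, C8–C8'), which releases the catalyst. The closest known reaction type is the palladium-catalysed formal [3+2] cycloaddition of vinyl epoxides with doubly activated alkenes. The oxolane ring closes in the C–C bond-forming event by 5-exo attack on the allyl unit, favoured over attack at the allyl terminus that would give a seven-membered ring, and this also secures the branched regiochemistry that leaves the vinyl group as the future C7'. C8' is controlled by the ligand, because the diastereomeric π-allyl complexes arising from the two epoxide enantiomers interconvert by π–σ–π isomerisation faster than the ring closes, so that the chiral pocket selects one allyl face and the racemate converges on one enantiomer. C7 is controlled relative to C8' by the substrate: since the oxa-Michael step is reversible, closure goes through the less crowded envelope in which the aryl group is pseudo-equatorial and turned away from the allyl–palladium–ligand unit, which gives the 2,4-trans ring. The step thus needs enantio-, regio- and trans-diastereoselection, secured in turn by the ligand, by five-membered ring formation and by reversibility of the first bond, while the aryl benzyl ether and the esters are spectators.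

Step 4
Reactants: 7 4-bromo-2,6-dimethoxyphenol
Product: 8 2-(benzyloxy)-5-bromo-1,3-dimethoxybenzene
Conditions: BnBr, K2CO3, DMF, 60 °C
Reagents that add atoms: benzyl bromide, BrCc1ccccc1
Why: Williamson ether synthesis of the hindered but acidic phenol, with the aryl bromide inert to carbonate.

Step 5
Reactants: 8 2-(benzyloxy)-5-bromo-1,3-dimethoxybenzene
Product: 9 [4-(benzyloxy)-3,5-dimethoxyphenyl]magnesium bromide
Conditions: Mg turnings, I2 (cat.), THF, reflux; solution titrated and used directly
Reagents that add atoms: magnesium, [Mg]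
Why: Grignard formation by insertion of magnesium into the aryl C–Br bond, the benzyl and methyl ethers being inert to the reagent.

Step 6
Reactants: 6 dimethyl (2R,4R)-2-[4-(benzyloxy)-3,5-dimethoxyphenyl]-4-ethenyloxolane-3,3-dicarboxylate
Product: 11 dimethyl (2R,4R)-2-[4-(benzyloxy)-3,5-dimethoxyphenyl]-4-formyloxolane-3,3-dicarboxylate, via vicinal diol 10 (not isolated)
Conditions: OsO4 (2 mol %), NaIO4 (4 equiv), 2,6-lutidine (2 equiv), 1,4-dioxane–H2O (3:1), rt; crude aldehyde used at once
Reagents that add atoms: osmium tetroxide, O=[Os](=O)(=O)=O (catalytic oxygen carrier); sodium periodate, [Na+].[O-]I(=O)(=O)=O (terminal oxygen source)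
Why: Lemieux–Johnson oxidation, in which OsO4 dihydroxylates the only alkene and periodate cleaves the diol to the aldehyde and formaldehyde, while 2,6-lutidine keeps the medium near neutral so that the enolisable C8' centre should not epimerise.

Step 7
Reactants: 11 dimethyl (2R,4R)-2-[4-(benzyloxy)-3,5-dimethoxyphenyl]-4-formyloxolane-3,3-dicarboxylate; 9 [4-(benzyloxy)-3,5-dimethoxyphenyl]magnesium bromide
Product: 13 methyl (1S,5R,8R)-4,8-bis[4-(benzyloxy)-3,5-dimethoxyphenyl]-2-oxo-3,7-dioxabicyclo[3.3.0]octane-1-carboxylate (cis-fused; C4 epimers), via bromomagnesium alkoxide 12 (not isolated)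
Conditions: 9 (1.2 equiv), THF, −78 °C → rt; then aq NH4Cl
Reagents that add atoms: none
Why: Grignard 1,2-addition to the aldehyde is much faster at −78 °C than attack on the hindered geminal esters or enolisation at C8', and on warming the alkoxide lactonises (intramolecular transesterification) onto the only ester it can reach, the one cis to C7', which makes C8 a stereocentre with the lactone carbonyl cis to C7' (the C7' configuration is immaterial because that centre later becomes CH2).

Step 8
Reactants: 13 methyl (1S,5R,8R)-4,8-bis[4-(benzyloxy)-3,5-dimethoxyphenyl]-2-oxo-3,7-dioxabicyclo[3.3.0]octane-1-carboxylate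
Product: 15 (1S,5R,8S)-4,8-bis[4-(benzyloxy)-3,5-dimethoxyphenyl]-3,7-dioxabicyclo[3.3.0]octan-2-one (cis-fused; C4 epimers), via lithium carboxylate 14 (not isolated)
Conditions: LiCl (3 equiv), H2O (2 equiv), DMSO, 140 °C
Reagents that add atoms: none
Why: Krapcho dealkoxycarbonylation, in which chloride demethylates the malonate-type ester by SN2 attack, the carboxylate loses CO2 to the lactone enolate and protonation can only give the cis-fused bicycle, so that H-8 ends up cis to H-8' and C9 trans to the C7 aryl group.

Step 9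
Reactants: 15 (1S,5R,8S)-4,8-bis[4-(benzyloxy)-3,5-dimethoxyphenyl]-3,7-dioxabicyclo[3.3.0]octan-2-one
Product: 17 (2S,3S,4R)-4-(4-hydroxy-3,5-dimethoxybenzyl)-2-(4-hydroxy-3,5-dimethoxyphenyl)oxolane-3-carboxylic acid, via bisphenol lactone 16 (not isolated)
Conditions: H2 (1 atm), Pd/C (10 wt %), EtOAc–AcOH (10:1), rt; stopped after uptake of 3 equiv H2
Reagents that add atoms: none
Why: Palladium-catalysed hydrogenolysis should cleave the two aryl benzyl ethers first and then the benzylic acyloxy C7'–O bond of the lactone, whose carboxylate is a better leaving group than the ring ether oxygen at C7, so the oxolane should survive if the uptake is limited, and no stereocentre is touched as C7' becomes CH2.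

Step 10
Reactants: 17 (2S,3S,4R)-4-(4-hydroxy-3,5-dimethoxybenzyl)-2-(4-hydroxy-3,5-dimethoxyphenyl)oxolane-3-carboxylic acid
Product: 18 (+)-(7S,8R,8'R)-5,5'-dimethoxylariciresinol, [(2S,3R,4R)-4-(4-hydroxy-3,5-dimethoxybenzyl)-2-(4-hydroxy-3,5-dimethoxyphenyl)oxolan-3-yl]methanol
Conditions: BH3·SMe2 (5 equiv), THF, 0 °C → rt; then MeOH, reflux
Reagents that add atoms: none
Why: Borane reduction of the carboxylic acid through an acyloxyborane is chemoselective here, the phenols merely forming borate esters that methanol cleaves, and it gives the C9 primary alcohol without affecting C7, C8 or C8'.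

**Compound list**

1 | syringaldehyde (4-hydroxy-3,5-dimethoxybenzaldehyde) | COc1cc(C=O)cc(OC)c1O | starting material
2 | 4-(benzyloxy)-3,5-dimethoxybenzaldehyde | COc1cc(C=O)cc(OC)c1OCc1ccccc1 | intermediate
3 | dimethyl malonate | COC(=O)CC(=O)OC | starting material
4 | dimethyl 2-[4-(benzyloxy)-3,5-dimethoxybenzylidene]malonate | COC(=O)C(=Cc1cc(OC)c(OCc2ccccc2)c(OC)c1)C(=O)OC | intermediate
5 | racemic 2-vinyloxirane | C=CC1CO1 | starting material
6 | dimethyl (2R,4R)-2-[4-(benzyloxy)-3,5-dimethoxyphenyl]-4-ethenyloxolane-3,3-dicarboxylate (aryl and vinyl trans) | C=C[C@H]1CO[C@H](c2cc(OC)c(OCc3ccccc3)c(OC)c2)C1(C(=O)OC)C(=O)OC | intermediate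
7 | 4-bromo-2,6-dimethoxyphenol | COc1cc(Br)cc(OC)c1O | starting material
8 | 2-(benzyloxy)-5-bromo-1,3-dimethoxybenzene | COc1cc(Br)cc(OC)c1OCc1ccccc1 | intermediate
9 | [4-(benzyloxy)-3,5-dimethoxyphenyl]magnesium bromide | COc1cc([Mg]Br)cc(OC)c1OCc1ccccc1 | intermediate
10 | dimethyl (2R,4R)-2-[4-(benzyloxy)-3,5-dimethoxyphenyl]-4-(1,2-dihydroxyethyl)oxolane-3,3-dicarboxylate (carbinol epimers) | OCC(O)[C@H]1CO[C@H](c2cc(OC)c(OCc3ccccc3)c(OC)c2)C1(C(=O)OC)C(=O)OC | intermediate (not isolated)
11 | dimethyl (2R,4R)-2-[4-(benzyloxy)-3,5-dimethoxyphenyl]-4-formyloxolane-3,3-dicarboxylate | O=C[C@H]1CO[C@H](c2cc(OC)c(OCc3ccccc3)c(OC)c2)C1(C(=O)OC)C(=O)OC | intermediate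
12 | bromomagnesium alkoxide of dimethyl (2R,4R)-2-[4-(benzyloxy)-3,5-dimethoxyphenyl]-4-{[4-(benzyloxy)-3,5-dimethoxyphenyl](hydroxy)methyl}oxolane-3,3-dicarboxylate (C7' epimers) | COc1cc(C(O[Mg]Br)[C@H]2CO[C@H](c3cc(OC)c(OCc4ccccc4)c(OC)c3)C2(C(=O)OC)C(=O)OC)cc(OC)c1OCc1ccccc1 | intermediate (not isolated)
13 | methyl (1S,5R,8R)-4,8-bis[4-(benzyloxy)-3,5-dimethoxyphenyl]-2-oxo-3,7-dioxabicyclo[3.3.0]octane-1-carboxylate (cis-fused; lignan C7 R, C8 S, C8' R; C7' epimers) | O=C1OC(c3cc(OC)c(OCc4ccccc4)c(OC)c3)[C@H]2CO[C@H](c3cc(OC)c(OCc4ccccc4)c(OC)c3)[C@@]12C(=O)OC | intermediate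
14 | lithium (1S,5R,8R)-4,8-bis[4-(benzyloxy)-3,5-dimethoxyphenyl]-2-oxo-3,7-dioxabicyclo[3.3.0]octane-1-carboxylate | O=C1OC(c3cc(OC)c(OCc4ccccc4)c(OC)c3)[C@H]2CO[C@H](c3cc(OC)c(OCc4ccccc4)c(OC)c3)[C@@]12C(=O)[O-].[Li+] | intermediate (not isolated)
15 | (1S,5R,8S)-4,8-bis[4-(benzyloxy)-3,5-dimethoxyphenyl]-3,7-dioxabicyclo[3.3.0]octan-2-one (cis-fused; lignan C7 S, C8 S, C8' R; C7' epimers) | O=C1OC(c3cc(OC)c(OCc4ccccc4)c(OC)c3)[C@H]2CO[C@H](c3cc(OC)c(OCc4ccccc4)c(OC)c3)[C@@H]12 | intermediate
16 | (1S,5R,8S)-4,8-bis(4-hydroxy-3,5-dimethoxyphenyl)-3,7-dioxabicyclo[3.3.0]octan-2-one (C7' epimers) | O=C1OC(c3cc(OC)c(O)c(OC)c3)[C@H]2CO[C@H](c3cc(OC)c(O)c(OC)c3)[C@@H]12 | intermediate (not isolated)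
17 | (2S,3S,4R)-4-(4-hydroxy-3,5-dimethoxybenzyl)-2-(4-hydroxy-3,5-dimethoxyphenyl)oxolane-3-carboxylic acid | COc1cc(C[C@H]2CO[C@H](c3cc(OC)c(O)c(OC)c3)[C@H]2C(=O)O)cc(OC)c1O | intermediate
18 | (+)-(7S,8R,8'R)-5,5'-dimethoxylariciresinol | COc1cc(C[C@H]2CO[C@H](c3cc(OC)c(O)c(OC)c3)[C@H]2CO)cc(OC)c1O | target

**Step count**

Total: 10 steps. Longest linear sequence: 8 steps (steps 1, 2, 3, 6, 7, 8, 9, 10 from syringaldehyde); the aryl Grignard arm (steps 4 and 5) is convergent.

**Steps most likely to fail**

Step 3. The ring closure may give insufficient enantioselection or an eroded 2,4-trans preference, and the strained epoxide may be consumed unproductively before the electron-rich, weakly electrophilic acceptor is engaged. The fallback sets out from 4 and generates the zwitterion by decarboxylative ionisation of 4-ethenyl-1,3-dioxolan-2-one (vinylethylene carbonate, C=CC1COC(=O)O1) instead of the epoxide, with Pd2(dba)3·CHCl3 and a BINOL-derived chiral phosphoramidite in THF. This is the known decarboxylative annulation of that carbonate with doubly activated alkenes; it releases the dipole slowly and uses a different ligand class. It comes back to the route at 6 and makes no new compound (F0).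

Step 9. Hydrogenolysis may run on past the lactone and cleave the benzylic C7–O bond of the oxolane once the para-phenols are free. The fallback sets out from 15 and removes the C7' oxygen by a radical route, so that palladium is needed only for a brief final debenzylation. LiAlH4 (THF, 0 °C) reduces the lactone to the 7'-hydroxy-4,4'-di-O-benzyl diol F1. TBSCl and imidazole (DMF, 0 °C) silylate only the primary C9 hydroxyl to give the 9-O-TBS ether F2. NaH, CS2 and then MeI (THF, 0 °C) give the benzylic S-methyl xanthate F3. Bu3SnH with AIBN (toluene, 80 °C, Barton–McCombie deoxygenation) gives the 7'-deoxy silyl ether F4. TBAF (THF) frees 4,4'-di-O-benzyl-5,5'-dimethoxylariciresinol F5. A short hydrogenolysis (H2, Pd/C, EtOAc, rt) that only has to cleave two aryl benzyl ethers comes back to the route at 18.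

Step 8. Chloride may open the electron-rich benzylic lactone at C7', or the material may degrade at 140 °C, with loss of the C8 control. The fallback sets out from 13 and separates hydrolysis from decarboxylation. Me3SnOH (1,2-dichloroethane, 80 °C, then dilute acid work-up) hydrolyses the methyl ester to the lactone carboxylic acid F6. Heating F6 in toluene at 110 °C effects decarboxylation of this malonic-type acid, again through the enol of the cis-fused lactone, and comes back to the route at 15.

**Further compounds**

F0 | step 3 | none | none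
F1 | step 9 | (7S,8R,8'R)-4,4'-di-O-benzyl-7'-hydroxy-5,5'-dimethoxylariciresinol (C7' epimers) | COc1cc(C(O)[C@H]2CO[C@H](c3cc(OC)c(OCc4ccccc4)c(OC)c3)[C@H]2CO)cc(OC)c1OCc1ccccc1
F2 | step 9 | 9-O-tert-butyldimethylsilyl ether of F1 | COc1cc(C(O)[C@H]2CO[C@H](c3cc(OC)c(OCc4ccccc4)c(OC)c3)[C@H]2CO[Si](C)(C)C(C)(C)C)cc(OC)c1OCc1ccccc1
F3 | step 9 | 7'-O-(methylsulfanyl)carbonothioyl derivative (S-methyl xanthate) of F2 | COc1cc(C(OC(=S)SC)[C@H]2CO[C@H](c3cc(OC)c(OCc4ccccc4)c(OC)c3)[C@H]2CO[Si](C)(C)C(C)(C)C)cc(OC)c1OCc1ccccc1
F4 | step 9 | (7S,8R,8'R)-4,4'-di-O-benzyl-9-O-tert-butyldimethylsilyl-5,5'-dimethoxylariciresinol | COc1cc(C[C@H]2CO[C@H](c3cc(OC)c(OCc4ccccc4)c(OC)c3)[C@H]2CO[Si](C)(C)C(C)(C)C)cc(OC)c1OCc1ccccc1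
F5 | step 9 | (7S,8R,8'R)-4,4'-di-O-benzyl-5,5'-dimethoxylariciresinol | COc1cc(C[C@H]2CO[C@H](c3cc(OC)c(OCc4ccccc4)c(OC)c3)[C@H]2CO)cc(OC)c1OCc1ccccc1
F6 | step 8 | (1S,5R,8R)-4,8-bis[4-(benzyloxy)-3,5-dimethoxyphenyl]-2-oxo-3,7-dioxabicyclo[3.3.0]octane-1-carboxylic acid (C7' epimers) | O=C1OC(c3cc(OC)c(OCc4ccccc4)c(OC)c3)[C@H]2CO[C@H](c3cc(OC)c(OCc4ccccc4)c(OC)c3)[C@@]12C(=O)O
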